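(Readings and results were generated by integration from invented constants; scatter was added.)

Sunday's run held less protic impurity than the new flask, 3.4 mM against 5.00 mM, and otherwise looks nearly the same, so I ask what that small step costs.

common to all: electrophile 0.050 M
- Sunday's: nucleophile 1 equiv (fed, over 15 s); free base 3 equiv; protic impurity 3.4 mM; run made earlier; the fed solution adds 1.0 times the starting volume
- Saturday's: nucleophile 1 equiv (fed, over 15 s); free base 3 equiv; protic impurity 7.5 mM; run made earlier; the fed solution adds 1.0 times the starting volume
- Monday's: nucleophile 1.5 equiv (fed, over 15 s); free base 3 equiv; protic impurity 5 mM; run made earlier; the fed solution adds 1.0 times the starting volume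
- flask: nucleophile 1.00 equiv (fed, over 15 s); free base 3.00 equiv; protic impurity 5.00 mM; the fed solution adds 1.0 times the starting volume; time 3.0 min

| run | time / min | electrophile / % | target / % |
|---|---|---|---|
| Sunday's | 0.417 | 72.0 | 20.8 |
| Sunday's | 1.33 | 32.6 | 33.0 |
| Sunday's | 2.50 | 15.0 | 32.9 |
| Sunday's | 4.00 | 4.7 | 32.2 |
| Saturday's | 0.250 | 84.1 | 10.9 |
| Saturday's | 0.667 | 59.5 | 24.4 |
| Saturday's | 1.50 | 32.1 | 32.3 |
| Saturday's | 4.00 | 8.7 | 30.2 |
| Monday's | 0.250 | 77.7 | 18.5 |
| Monday's | 0.667 | 43.7 | 36.5 |
| Monday's | 1.50 | 16.4 | 45.0 |
| Monday's | 4.00 | 0.3 | 47.6 |

(each reading ± 1 percentage point)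

- amounts are per litre of the starting volume; all of the dose is in the solution fed
- the earlier runs do not show how much of nucleophile is bound; that part of a forecast is a guess

- part of the electrophile that has reacted at 3.0 min
- share of the unused nucleophile that is free and not bound as protonated nucleophile, at 3.0 min

I count the impurity as taking nucleophile one for one. That leaves 93.2 % of the electrophile charge to spend on Sunday and 90.0 % in the new flask. Saturday's electrophile used is more than its nucleophile after impurity, and its target does not rise between its last two readings. So I take it that target picks up a second electrophile, and that this pair costs one nucleophile. The table holds this mass balance at the last readings, in percent of the electrophile charged.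

| Run | after impurity | electrophile used | unused |
|---|---|---|---|
| Sunday's | 93.2 % | 95.3 % | 29.5 % |
| Saturday's | 85.0 % | 91.3 % | 24.2 % |
| Monday's | 140 % | 99.7 % | 66.3 % |

The forecast gives 88 % reacted and 85 % free, reading that “a second route consumes it without forming target”. My own reckoning interpolates the logarithm of the electrophile between the readings on either side of 3.0 min, which gives 10.2 % left on Sunday and 14.7 % left on Saturday. The new flask's impurity lies between theirs, so I take their mean, 12.4 % left, or 87.6 % reacted. With that and a target of 31.2 %, the mean of Sunday's and Saturday's last readings, I reckon 30.6 % unused. This unused nucleophile, free and bound together, is the equivalents charged, less c(protic impurity)/c(electrophile), less the sum of electrophile used and target divided by two. The forecast's reasoning has about 67 percent of the charge, so here we differ. The bound part I cannot read, so I offer no share of my own.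

The flask gives 88.4 % reacted and 80.6 % free, and both forecast values hold.

    electrophile + nucleophile ⇌ acid set free + target (K = 1.10, k = 0.760 M⁻¹ s⁻¹)
    electrophile + target → side product (k = 0.690 M⁻¹ s⁻¹)
    nucleophile + acid set free ⇌ protonated nucleophile, settled at all times (K = 3500 M⁻¹)
    acid set free + free base ⇌ salt of the base, settled at all times (K = 3200 M⁻¹)
    nucleophile + protic impurity → quenched reagent (k = 3.50 M⁻¹ s⁻¹)

With the flask's target of 31.8 %, the balance leaves 29.9 % unused, beside my 30.6 %, and 80.6 % of that is the 24 % of its charge still free. The neighbour charged 0.250 equiv of nucleophile keeps 38.7 % of its impurity; its balance leaves 4.02 % of its own charge unused, and 93.6 % of that is the 3.76 % still free. In the flask, the loss of electrophile with target to side product and the salt formation of the free base act together on the conversion: taken away in turn, they leave 68.6 % and 72.2 %.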